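At early times the readings came near the middle question, though they began after the earliest asked time: in the alpha run at 6.00 min, the isomer of the product A read 1.12 times the target. The last epsilon reading of the target, 1.5% at 50.0 min, carried a scatter of 0.5 percentage points, and the flask was asked at 80 min, so its end had to be reckoned.

| flask | starting material | protic impurity | remark | time |
|---|---|---|---|---|
| alpha | 0.27 M | 0.162 M | run made earlier |  |
| epsilon | 1.1 M | 0.162 M | run made earlier |  |
| beta | 0.54 M | 0.24 M | run made earlier |  |
| flask | 0.54 M | 0.162 M |  | 80 min |

- alpha (time / min: isomer of the product A / %, target / %): 4.00: 6.0, 10.0; 6.00: 12.3, 11.0; 10.0: 15.6, 9.7; 20.0: 22.0, 6.3; 30.0: 24.6, 2.5; 50.0: 26.0, 0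
- epsilon (time / min: isomer of the product A / %, target / %): 8.00: 14.9, 10.9; 15.0: 23.6, 9.0; 25.0: 29.7, 4.6; 30.0: 31.9, 3.4; 40.0: 34.3, 2.6; 50.0: 36.5, 1.5
- beta (time / min: isomer of the product A / %, target / %): 4.00: 6.8, 9.0; 12.0: 15.9, 8.7; 20.0: 20.8, 5.9; 30.0: 22.9, 3.0; 50.0: 25.0, 0.4

(readings scatter by 0.5 percentage points)

- the earlier runs were read with a standard deviation of 0.5 percentage points
- steps thought possible: target <-> isomer of the product B; target -> over-reaction product; other conformer + protic impurity -> quenched substrate; starting material -> target; starting material <-> other conformer; other conformer -> isomer of the product A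

* ratio of isomer of the product A to target at 40 s
* ratio of isomer of the product A to target at 6.0 min
* ratio of isomer of the product A to target at 80 min

Alpha and epsilon share the flask's impurity charge, and the geometric middle of their starting charges, 0.545 M, lies near the flask's 0.54 M. Late in the runs, the target's half-life read 7.50 min in alpha and 15.5 min in epsilon. Averaging the two rates gave a half-life of 10.1 min. I called n the number of these half-lives between 30.0 min and 80 min, which came to 4.95. On this reckoning, each unit of n counted one more halving of the target. Starting from the mean of the two runs' target readings at 30.0 min and the mean of their last readings of the isomer of the product A, I reckoned a ratio of 327.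

One number was not enough: n was 6.67 on alpha's half-life and 3.23 on epsilon's, which moved the ratio from 99.6 to 1080.

The forecast gave 0.17 at 40 s, 1.1 at 6.0 min and 120 at 80 min, with a range of 40 to 350 for the last, calling the tail “poorly defined because epsilon hints at a reservoir in isomer B”. My 327 stood higher than its value.

The flask gave 0.132, 0.988 and 432.

    target ⇌ isomer of the product B (K = 0.120, k = 0.00440 s⁻¹)
    target → over-reaction product (k = 0.00270 s⁻¹)
    other conformer + protic impurity → quenched substrate (k = 0.0130 M⁻¹ s⁻¹)
    starting material → target (k = 0.00130 s⁻¹)
    starting material ⇌ other conformer (K = 1.20, k = 0.00830 s⁻¹)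
    other conformer → isomer of the product A (k = 0.00100 s⁻¹)

In the flask the target fell from 1.48% at 40.0 min to 0.0714% at 80.0 min, a half-life of 9.14 min, which made n 5.47 instead of 4.95. A neighbouring flask kept the impurity charge but held 0.14 M of starting material, less than alpha, and I counted on alpha's readings: n of 6.67 gave a ratio of 1060. That neighbouring flask gave 2190 at 80 min.

The data are calculated from invented constants; scatter was added.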